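A small charge of starting material read a larger percent of target at the same partner charge: the last 3 readings of the south-east run, at half the east charge, average 3.53%, and those of the east run 3.07%.

| flask | starting material | partner | remark | time |
|---|---|---|---|---|
| east | 0.20 M | 0.20 M | run made earlier |  |
| south-east | 0.10 M | 0.20 M | run made earlier |  |
| south-west | 0.15 M | 0.20 M | run made earlier |  |
| ash | 0.20 M | 0.200 M | everything together in a closed stirred flask, run for 40 min | 40 min |
| oak | 0.20 M | 0.200 M | a tube with plug flow, the mixed feed as stated, residence time 40 min | 40 min |
| alder | 0.20 M | 0.200 M | one stirred flow tank at steady state, fed with the mixture as stated, mean residence time 400 min |  |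
| birch | 0.20 M | 0.200 M | a single well-mixed tank run continuously and read at steady state, 40 min in it on average |  |

| run | time / min | target / % |
|---|---|---|
| east | 1.33 | 0.6 |
| east | 4.00 | 1.4 |
| east | 6.00 | 1.7 |
| east | 10.0 | 2.8 |
| east | 15.0 | 3.1 |
| east | 20.0 | 3.0 |
| east | 25.0 | 3.1 |
| south-east | 6.00 | 2.5 |
| south-east | 15.0 | 3.1 |
| south-east | 20.0 | 3.7 |
| south-east | 30.0 | 2.7 |
| south-east | 40.0 | 3.7 |
| south-east | 50.0 | 4.2 |
| south-west | 6.00 | 1.8 |
| south-west | 15.0 | 3.0 |
| south-west | 20.0 | 3.0 |
| south-west | 30.0 | 3.6 |
| south-west | 40.0 | 3.2 |
| south-west | 50.0 | 3.9 |

(each reading ± 0.3 percentage points)

* the set-up with the highest amount of target at the outlet or at the end, in percent of the starting material put in ("none" if the first two lie within 2 percentage points) (ash / oak / alder / birch / none)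
* amount of target at the outlet or at the end, in percent of the starting material put in, ash
* amount of target at the outlet or at the end, in percent of the starting material put in, oak
* amount of target at the outlet or at the end, in percent of the starting material put in, alder
* amount of target at the outlet or at the end, in percent of the starting material put in, birch

- the stated concentrations are those of everything mixed, before any reaction; amounts are the same in each set-up
- the earlier runs were made in a closed, stirred flask

We turn the question round: for a set-up to stand 2 percentage points above the plateau read in the east run, it must reach 5.07%. The east run gains 1.4% in its first 4.00 min, so its plateau divided by that first rate gives the settling time, the time to the plateau at the first rate, 8.76 min. Ash and oak last 4.57 settling times, so we place both at 3.07%. In a stirred tank we estimate the fraction of charged starting material unconverted as one over one plus residence time per settling time, that ratio being a Damköhler number: 2.14% in alder, 18.0% in birch. Treating that low standing level like a small charge, an assumption of ours, we read target as a power of that fraction, with exponent 0.204 from the two runs, so reaching 5.07% asks for a fraction of 8.57%. Alder lies below that, birch above. We commit to 6.73% for alder and 4.36% for birch, so alder is best. The exponent is a reading through the scatter, and those runs held the partner charge.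

The forecast differs: none best, with 3.1% for ash, 3.1% for oak, 3.1% for alder and 2.8% for birch, on the ground: “Every set-up here uses the east concentrations”.

The simulation names alder: ash 3.50%, oak 3.50%, alder 10.2%, birch 7.20%.

    starting material → side product (k = 0.00250 s⁻¹)
    starting material → intermediate A (k = 5.80 × 10⁻⁴ s⁻¹)
    partner + intermediate A ⇌ intermediate B (K = 1.80 M⁻¹, k = 0.0500 M⁻¹ s⁻¹)
    partner + intermediate A → target (k = 0.0150 M⁻¹ s⁻¹)
    2 partner → self-condensation product (k = 0.0240 M⁻¹ s⁻¹)
    partner → decomposed reagent (k = 0.00200 s⁻¹)

Alder holds 1.33% of the charged starting material, beside our 2.14%, and its target exceeds our 6.73%; birch, reckoned at 4.36%, also gives more. Oak ends after 4.57 settling times with 0.062% of its starting material and 0.078% of its partner left. Left ten times as long, to 400 min, oak shows 3.52% target, a change of 0.020 points.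

The runs were computed on assumed constants; scatter was added.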